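**Remark (one assumption):** the target is read as: upper unit 2R,3R,4R (2,3-cis, 3,4-trans), lower unit 2R,3S with the ester on its C3 oxygen.

**Plan**
1. Cuts: first the ten O–benzyl bonds; then, at upper C4, both the C4–C8 bond to ring D of the lower unit and the C4–C4a bond to ring A. This opens ring C of the upper unit to the acyclic aldehyde 10 and the benzylated catechin ester 14.
2. Enabling feature: upper C4 is a methine bonded to two phloroglucinol-type rings (C4a of ring A, C8 of ring D) and sits ortho to the ring A ether oxygen O1. It is therefore an aldehyde carbon that can be arylated twice, first within the molecule (closing ring C), then by the lower unit.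
3. Aldehyde 10 is cut at O1–C2 (Mitsunobu aryl ether) and C2–aryl (Grignard) back to (R)-glyceraldehyde acetonide.
4. Forward order: all aromatic rings and the lower ring C are brought in intact; the upper ring C is the last ring, closed in the same operation that makes the interflavan bond; global hydrogenolysis ends the route.
5. Stereochemistry: lower C2/C3 from (+)-catechin; upper C3 from the glyceraldehyde; upper C2 by Felkin–Anh addition then Mitsunobu inversion; upper C4 by attack anti to the C3 benzyloxy group on the ring C cation.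

Key step: step 9

**Step 1**
Reactants: 1 4-bromo-1,2-bis(benzyloxy)benzene; 2 (R)-2,2-dimethyl-1,3-dioxolane-4-carbaldehyde
Product: 4 (S)-[3,4-bis(benzyloxy)phenyl][(4R)-2,2-dimethyl-1,3-dioxolan-4-yl]methanol, via arylmagnesium bromide 3 (not isolated)
Conditions: Mg, THF, rt; then 2, THF, −78 → 0 °C; aq. NH4Cl
Reagents that add atoms: none
Why: Grignard addition to an α-alkoxy aldehyde under Felkin–Anh (non-chelation) control should deliver the aryl group anti to the dioxolane C–O bond and give mainly the anti (S)-carbinol, the minor syn epimer being removable by chromatography.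

**Step 2**
Reactants: 4 (S)-[3,4-bis(benzyloxy)phenyl][(4R)-2,2-dimethyl-1,3-dioxolan-4-yl]methanol; 5 3,5-bis(benzyloxy)phenol
Product: 6 (4R)-4-{(R)-[3,5-bis(benzyloxy)phenoxy][3,4-bis(benzyloxy)phenyl]methyl}-2,2-dimethyl-1,3-dioxolane
Conditions: PPh3, DIAD, toluene, 0 °C → rt
Reagents that add atoms: none
Why: Mitsunobu etherification of a secondary benzylic alcohol with a phenol is an SN2 displacement of the oxyphosphonium ion, so the ring A oxygen should enter with inversion and set the (R)-configured O1–C2 bond, syn to the dioxolane oxygen (the epicatechin 2,3-cis relationship).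

**Step 3**
Reactants: 6 (4R)-4-{(R)-[3,5-bis(benzyloxy)phenoxy][3,4-bis(benzyloxy)phenyl]methyl}-2,2-dimethyl-1,3-dioxolane
Product: 7 (2R,3R)-3-[3,5-bis(benzyloxy)phenoxy]-3-[3,4-bis(benzyloxy)phenyl]propane-1,2-diol
Conditions: AcOH/H2O (4:1), 45 °C
Reagents that add atoms: none
Why: Mild aqueous acid hydrolysis of the isopropylidene acetal should free the 1,2-diol without touching the benzyl ethers, the aryl ether or either stereocentre.

**Step 4**
Reactants: 7 (2R,3R)-3-[3,5-bis(benzyloxy)phenoxy]-3-[3,4-bis(benzyloxy)phenyl]propane-1,2-diol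
Product: 8 (4R)-4-{(R)-[3,5-bis(benzyloxy)phenoxy][3,4-bis(benzyloxy)phenyl]methyl}-2-phenyl-1,3-dioxolane (both epimers at the acetal carbon)
Conditions: PhCH(OMe)2, CSA (cat.), CH2Cl2, rt
Reagents that add atoms: benzaldehyde dimethyl acetal, COC(OC)c1ccccc1
Why: Acid-catalysed transacetalisation should give the five-membered benzylidene acetal, whose acetal-carbon epimers are inconsequential, as the carrier of the future C3 benzyl ether.

**Step 5**
Reactants: 8 (4R)-4-{(R)-[3,5-bis(benzyloxy)phenoxy][3,4-bis(benzyloxy)phenyl]methyl}-2-phenyl-1,3-dioxolane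
Product: 9 (2R,3R)-2-(benzyloxy)-3-[3,5-bis(benzyloxy)phenoxy]-3-[3,4-bis(benzyloxy)phenyl]propan-1-ol
Conditions: i-Bu2AlH (DIBAL-H), CH2Cl2, −78 → 0 °C; aq. KNaC4H4O6 (potassium sodium tartrate)
Reagents that add atoms: none
Why: Regioselective reductive opening of a 4-substituted 2-phenyl-1,3-dioxolane with i-Bu2AlH: aluminium binds the less hindered primary oxygen, that acetal C–O bond breaks and hydride is delivered to the oxocarbenium ion, which should leave the benzyl group on the secondary oxygen and the primary alcohol free.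

**Step 6**
Reactants: 9 (2R,3R)-2-(benzyloxy)-3-[3,5-bis(benzyloxy)phenoxy]-3-[3,4-bis(benzyloxy)phenyl]propan-1-ol
Product: 10 (2S,3R)-2-(benzyloxy)-3-[3,5-bis(benzyloxy)phenoxy]-3-[3,4-bis(benzyloxy)phenyl]propanal
Conditions: Dess–Martin periodinane, CH2Cl2, 0 °C → rt
Reagents that add atoms: none
Why: Dess–Martin oxidation of the primary alcohol under near-neutral conditions should give the α-benzyloxy aldehyde without epimerisation; it is used at once.

**Step 7**
Reactants: 11 (+)-catechin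
Product: 12 (2R,3S)-5,7-bis(benzyloxy)-2-[3,4-bis(benzyloxy)phenyl]chroman-3-ol
Conditions: BnBr, K2CO3, DMF, 0 °C → rt
Reagents that add atoms: benzyl bromide, BrCc1ccccc1
Why: Williamson benzylation with carbonate base is selective for the four phenolic hydroxyls over the secondary C3 alcohol and leaves C2 and C3 of catechin untouched.

**Step 8**
Reactants: 12 (2R,3S)-5,7-bis(benzyloxy)-2-[3,4-bis(benzyloxy)phenyl]chroman-3-ol; 13 4-(benzyloxy)benzoic acid
Product: 14 (2R,3S)-5,7-bis(benzyloxy)-2-[3,4-bis(benzyloxy)phenyl]chroman-3-yl 4-(benzyloxy)benzoate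
Conditions: DCC, DMAP (cat.), CH2Cl2, rt
Reagents that add atoms: none
Why: Steglich esterification acylates the only free hydroxyl, and C3 keeps its configuration because the C3–O bond is not broken.

**Step 9**
Reactants: 10 (2S,3R)-2-(benzyloxy)-3-[3,5-bis(benzyloxy)phenoxy]-3-[3,4-bis(benzyloxy)phenyl]propanal; 14 (2R,3S)-5,7-bis(benzyloxy)-2-[3,4-bis(benzyloxy)phenyl]chroman-3-yl 4-(benzyloxy)benzoate (3 equiv, excess recovered)
Product: 17 (2R,3S)-5,7-bis(benzyloxy)-2-[3,4-bis(benzyloxy)phenyl]-8-{(2R,3R,4R)-3,5,7-tris(benzyloxy)-2-[3,4-bis(benzyloxy)phenyl]chroman-4-yl}chroman-3-yl 4-(benzyloxy)benzoate, via flavan-4-ol 15 (not isolated), via flavan-4-yl cation 16 (not isolated)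
Conditions: TMSOTf (0.2 equiv), 4 Å molecular sieves (take up the water formed), CH2Cl2, −78 → −30 °C; Et3N quench
Reagents that add atoms: none
Why: TMSOTf activates the aldehyde of 10, and C2 of the 3,5-bis(benzyloxy)phenoxy ring (ortho to the ether oxygen, ortho and para to the two benzyloxy groups) attacks it in a 6-exo-trig Friedel–Crafts hydroxyalkylation that closes ring C of the upper unit as flavan-4-ol 15; 15 then ionises to the C4 cation 16, stabilised by O1 and the C5/C7 oxygens of ring A, and 16 is captured by C8 of 14, the aldehyde oxygen leaving as water. The closest known reaction types are the one-pot double Friedel–Crafts reaction of an aldehyde with one tethered and one external arene (2-aryloxybenzaldehydes plus arenes to 9-arylxanthenes, biaryl-2-carbaldehydes plus arenes to 9-arylfluorenes) and, for the second half, the standard Lewis acid condensation of 4-oxygenated benzylated flavan-3-ols with flavan-3-ol nucleophiles. The only new stereocentre, C4, is set under substrate control: in the half-chair cation the C2 aryl group is equatorial and the C3 benzyloxy group axial, so the arene should add to the face anti to C3–OBn and give the 3,4-trans (4β, 4R) product, while C2 and C3 are carried in unchanged from 10. Ring closure should precede intermolecular capture of the aldehyde because of the effective molarity of the tethered phloroglucinol-type ring, which is also far more nucleophilic than the catechol-type ring B (that ring could only close a five-membered ring); should 14 add first, the resulting ring D benzylic cation would be closed onto ring A to the same constitution. Regioselectivity for C8 over C6 of 14 is the usual one for 5,7-di-O-benzyl flavan-3-ols, and the excess of 14 should suppress attack of ring A of a second molecule of 10 or of 17 on the cation.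

**Step 10**
Reactants: 17 (2R,3S)-5,7-bis(benzyloxy)-2-[3,4-bis(benzyloxy)phenyl]-8-{(2R,3R,4R)-3,5,7-tris(benzyloxy)-2-[3,4-bis(benzyloxy)phenyl]chroman-4-yl}chroman-3-yl 4-(benzyloxy)benzoate
Product: 18 (2R,3S)-2-(3,4-dihydroxyphenyl)-8-[(2R,3R,4R)-2-(3,4-dihydroxyphenyl)-3,5,7-trihydroxychroman-4-yl]-5,7-dihydroxychroman-3-yl 4-hydroxybenzoate
Conditions: H2 (1 atm), Pd(OH)2/C, THF/MeOH/H2O, rt
Reagents that add atoms: none
Why: Hydrogenolysis over Pd(OH)2/C should cleave all ten benzyl ethers while the aryl ester, the interflavan bond and the ring C ether bonds, which survive these conditions in benzylated procyanidins, stay intact.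

**Compound list**
1 | 4-bromo-1,2-bis(benzyloxy)benzene | Brc1ccc(OCc2ccccc2)c(OCc2ccccc2)c1 | starting material
2 | (R)-2,2-dimethyl-1,3-dioxolane-4-carbaldehyde | CC1(C)OC[C@H](C=O)O1 | starting material
3 | [3,4-bis(benzyloxy)phenyl]magnesium bromide | Br[Mg]c1ccc(OCc2ccccc2)c(OCc2ccccc2)c1 | intermediate
4 | (S)-[3,4-bis(benzyloxy)phenyl][(4R)-2,2-dimethyl-1,3-dioxolan-4-yl]methanol | CC1(C)OC[C@H]([C@@H](O)c2ccc(OCc3ccccc3)c(OCc3ccccc3)c2)O1 | intermediate
5 | 3,5-bis(benzyloxy)phenol | Oc1cc(OCc2ccccc2)cc(OCc2ccccc2)c1 | starting material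
6 | (4R)-4-{(R)-[3,5-bis(benzyloxy)phenoxy][3,4-bis(benzyloxy)phenyl]methyl}-2,2-dimethyl-1,3-dioxolane | CC1(C)OC[C@H]([C@H](Oc2cc(OCc3ccccc3)cc(OCc3ccccc3)c2)c2ccc(OCc3ccccc3)c(OCc3ccccc3)c2)O1 | intermediate
7 | (2R,3R)-3-[3,5-bis(benzyloxy)phenoxy]-3-[3,4-bis(benzyloxy)phenyl]propane-1,2-diol | OC[C@H]([C@H](Oc1cc(OCc2ccccc2)cc(OCc2ccccc2)c1)c1ccc(OCc2ccccc2)c(OCc2ccccc2)c1)O | intermediate
8 | (4R)-4-{(R)-[3,5-bis(benzyloxy)phenoxy][3,4-bis(benzyloxy)phenyl]methyl}-2-phenyl-1,3-dioxolane (acetal epimers) | c1ccccc1C1OC[C@H]([C@H](Oc2cc(OCc3ccccc3)cc(OCc3ccccc3)c2)c2ccc(OCc3ccccc3)c(OCc3ccccc3)c2)O1 | intermediate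
9 | (2R,3R)-2-(benzyloxy)-3-[3,5-bis(benzyloxy)phenoxy]-3-[3,4-bis(benzyloxy)phenyl]propan-1-ol | OC[C@H]([C@H](Oc1cc(OCc2ccccc2)cc(OCc2ccccc2)c1)c1ccc(OCc2ccccc2)c(OCc2ccccc2)c1)OCc1ccccc1 | intermediate
10 | (2S,3R)-2-(benzyloxy)-3-[3,5-bis(benzyloxy)phenoxy]-3-[3,4-bis(benzyloxy)phenyl]propanal | O=C[C@H]([C@H](Oc1cc(OCc2ccccc2)cc(OCc2ccccc2)c1)c1ccc(OCc2ccccc2)c(OCc2ccccc2)c1)OCc1ccccc1 | intermediate
11 | (+)-catechin, (2R,3S) | O[C@H]1Cc2c(O)cc(O)cc2O[C@@H]1c1ccc(O)c(O)c1 | starting material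
12 | (2R,3S)-5,7-bis(benzyloxy)-2-[3,4-bis(benzyloxy)phenyl]chroman-3-ol | O[C@H]1Cc2c(OCc3ccccc3)cc(OCc3ccccc3)cc2O[C@@H]1c1ccc(OCc2ccccc2)c(OCc2ccccc2)c1 | intermediate
13 | 4-(benzyloxy)benzoic acid | O=C(O)c1ccc(OCc2ccccc2)cc1 | starting material
14 | (2R,3S)-5,7-bis(benzyloxy)-2-[3,4-bis(benzyloxy)phenyl]chroman-3-yl 4-(benzyloxy)benzoate | O=C(O[C@H]1Cc2c(OCc3ccccc3)cc(OCc3ccccc3)cc2O[C@@H]1c1ccc(OCc2ccccc2)c(OCc2ccccc2)c1)c1ccc(OCc2ccccc2)cc1 | intermediate
15 | (2R,3R,4RS)-3,5,7-tris(benzyloxy)-2-[3,4-bis(benzyloxy)phenyl]chroman-4-ol | OC1c2c(OCc3ccccc3)cc(OCc3ccccc3)cc2O[C@H](c2ccc(OCc3ccccc3)c(OCc3ccccc3)c2)[C@@H]1OCc1ccccc1 | intermediate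
16 | (2R,3R)-3,5,7-tris(benzyloxy)-2-[3,4-bis(benzyloxy)phenyl]chroman-4-ylium | [CH+]1c2c(OCc3ccccc3)cc(OCc3ccccc3)cc2O[C@H](c2ccc(OCc3ccccc3)c(OCc3ccccc3)c2)[C@@H]1OCc1ccccc1 | intermediate
17 | (2R,3S)-5,7-bis(benzyloxy)-2-[3,4-bis(benzyloxy)phenyl]-8-{(2R,3R,4R)-3,5,7-tris(benzyloxy)-2-[3,4-bis(benzyloxy)phenyl]chroman-4-yl}chroman-3-yl 4-(benzyloxy)benzoate | O=C(O[C@H]1Cc2c(OCc3ccccc3)cc(OCc3ccccc3)c([C@H]3c4c(OCc5ccccc5)cc(OCc5ccccc5)cc4O[C@H](c4ccc(OCc5ccccc5)c(OCc5ccccc5)c4)[C@@H]3OCc3ccccc3)c2O[C@@H]1c1ccc(OCc2ccccc2)c(OCc2ccccc2)c1)c1ccc(OCc2ccccc2)cc1 | intermediate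
18 | (2R,3S)-2-(3,4-dihydroxyphenyl)-8-[(2R,3R,4R)-2-(3,4-dihydroxyphenyl)-3,5,7-trihydroxychroman-4-yl]-5,7-dihydroxychroman-3-yl 4-hydroxybenzoate | O=C(O[C@H]1Cc2c(O)cc(O)c([C@H]3c4c(O)cc(O)cc4O[C@H](c4ccc(O)c(O)c4)[C@@H]3O)c2O[C@@H]1c1ccc(O)c(O)c1)c1ccc(O)cc1 | target

**Totals**
Total step count: 10. Longest linear sequence: 8 steps (steps 1–6, 9, 10).

**Steps most likely to fail**

Step 9. What may go wrong: intermolecular arylation of the aldehyde before ring closure with poor control at C4, self-condensation of the ring C cation with ring A of a second molecule (oligomerisation), acid ionisation of the acyclic O1–C2 benzylic ether with loss of C2 integrity, or loss of H3 to a flav-3-ene. The fallback separates ring closure from coupling. It sets out from 10, which is converted with HC(OMe)3 and PPTS in MeOH into (2S,3R)-2-(benzyloxy)-3-[3,5-bis(benzyloxy)phenoxy]-3-[3,4-bis(benzyloxy)phenyl]-1,1-dimethoxypropane F1. F1 is cyclised by BF3·OEt2 in CH2Cl2/MeOH at −40 °C (Friedel–Crafts cyclisation of an aryloxy acetal with methanol as the cation trap) to the isolable (2R,3R,4RS)-3,5,7-tris(benzyloxy)-2-[3,4-bis(benzyloxy)phenyl]-4-methoxychroman F2. F2 is then condensed with 14 under TMSOTf in CH2Cl2 at −78 °C, the classical 4-alkoxyflavan coupling, and the route is rejoined at 17.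

Step 2. What may go wrong: partial ionisation of the electron-rich benzylic oxyphosphonium ion (erosion of configuration at C2), or elimination and slow displacement at the hindered carbinol. The fallback forms the aryl ether without breaking the C–O bond of the stereocentre. It sets out from 4, which is oxidised with Dess–Martin periodinane to [3,4-bis(benzyloxy)phenyl][(4R)-2,2-dimethyl-1,3-dioxolan-4-yl]methanone F3. Felkin–Anh reduction of F3 with LiBH(s-Bu)3 in THF at −78 °C should give the syn carbinol (R)-[3,4-bis(benzyloxy)phenyl][(4R)-2,2-dimethyl-1,3-dioxolan-4-yl]methanol F4. F4 is O-arylated with retention by 1-iodo-3,5-bis(benzyloxy)benzene in an Ullmann etherification (CuI, 3,4,7,8-tetramethyl-1,10-phenanthroline, Cs2CO3, toluene, 110 °C), and the route is rejoined at 6.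

Step 5. What may go wrong: poor regioselectivity of acetal opening, with the benzyl group ending on the primary oxygen, if aluminium chelates between the secondary acetal oxygen and the neighbouring aryl ether oxygen. The fallback differentiates the two hydroxyls by stepwise protection. It sets out from 7, whose primary hydroxyl is silylated (TBSCl, imidazole, CH2Cl2, 0 °C) to (2R,3R)-1-(tert-butyldimethylsilyloxy)-3-[3,5-bis(benzyloxy)phenoxy]-3-[3,4-bis(benzyloxy)phenyl]propan-2-ol F5. The secondary hydroxyl is benzylated under neutral conditions (2-benzyloxy-1-methylpyridinium triflate, MgO, PhCF3, 85 °C) to tert-butyl{(2R,3R)-2-(benzyloxy)-3-[3,5-bis(benzyloxy)phenoxy]-3-[3,4-bis(benzyloxy)phenyl]propoxy}dimethylsilane F6. TBAF in THF then removes the silyl group and the route is rejoined at 9.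

**Further compounds**
F1 | step 9 | (2S,3R)-2-(benzyloxy)-3-[3,5-bis(benzyloxy)phenoxy]-3-[3,4-bis(benzyloxy)phenyl]-1,1-dimethoxypropane | COC(OC)[C@H]([C@H](Oc1cc(OCc2ccccc2)cc(OCc2ccccc2)c1)c1ccc(OCc2ccccc2)c(OCc2ccccc2)c1)OCc1ccccc1
F2 | step 9 | (2R,3R,4RS)-3,5,7-tris(benzyloxy)-2-[3,4-bis(benzyloxy)phenyl]-4-methoxychroman | COC1c2c(OCc3ccccc3)cc(OCc3ccccc3)cc2O[C@H](c2ccc(OCc3ccccc3)c(OCc3ccccc3)c2)[C@@H]1OCc1ccccc1
F3 | step 2 | [3,4-bis(benzyloxy)phenyl][(4R)-2,2-dimethyl-1,3-dioxolan-4-yl]methanone | CC1(C)OC[C@H](C(=O)c2ccc(OCc3ccccc3)c(OCc3ccccc3)c2)O1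
F4 | step 2 | (R)-[3,4-bis(benzyloxy)phenyl][(4R)-2,2-dimethyl-1,3-dioxolan-4-yl]methanol | CC1(C)OC[C@H]([C@H](O)c2ccc(OCc3ccccc3)c(OCc3ccccc3)c2)O1
F5 | step 5 | (2R,3R)-1-(tert-butyldimethylsilyloxy)-3-[3,5-bis(benzyloxy)phenoxy]-3-[3,4-bis(benzyloxy)phenyl]propan-2-ol | CC(C)(C)[Si](C)(C)OC[C@H]([C@H](Oc1cc(OCc2ccccc2)cc(OCc2ccccc2)c1)c1ccc(OCc2ccccc2)c(OCc2ccccc2)c1)O
F6 | step 5 | tert-butyl{(2R,3R)-2-(benzyloxy)-3-[3,5-bis(benzyloxy)phenoxy]-3-[3,4-bis(benzyloxy)phenyl]propoxy}dimethylsilane | CC(C)(C)[Si](C)(C)OC[C@H]([C@H](Oc1cc(OCc2ccccc2)cc(OCc2ccccc2)c1)c1ccc(OCc2ccccc2)c(OCc2ccccc2)c1)OCc1ccccc1
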